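## Structural features

Digriseophene A (15) is built from two identical benzophenone halves joined through one CH2 group between their rings A. Ring A is a phloroglucinol nucleus with five substituents: the ketone carbon sits between two hydroxyl-bearing carbons, the single methoxy group is para to the ketone, and the bridge carbon lies between the methoxy-bearing carbon and one hydroxyl-bearing carbon, which leaves one ring CH. Ring B is an orsellinic acid nucleus (4-OH, 2-OMe, 6-Me) bound through C1 to the ketone, so each diaryl ketone has four ortho substituents and is strongly hindered. There is no stereocentre, hence no neighbouring stereocentres, and only constitution has to be controlled. Fragile features are the electron-rich polyphenol rings (air oxidation as phenoxides), the diarylmethane bridge between two phloroglucinol rings (acid-induced scission, exchange through a quinone methide in hot alkali) and the aryl methyl ethers ortho to the ketones (labile to strong Lewis acids). The real difficulties are to place exactly one CH2 between two very nucleophilic rings without oligomers, to form the hindered ketones, and to tell the three oxygens of each ring A apart. The key step uses the fact that the bridge CH2 and the two ring A carbons bound to it form a C3 unit whose ends both continue into oxygen-bearing ring carbons. Read through both rings A, the thirteen carbons (six per ring plus the bridge) form one unbranched chain with oxygen on C1, C3, C5, C9, C11 and C13: a glutarate core (C5 to C9) lengthened on each side by an acetoacetate unit.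

## Logic of the disconnections

15 back to 14. The two benzyl–oxygen bonds on the rings B are cut. The ring B hydroxyl para to the ketone is about as acidic as the ring A hydroxyl that must be methylated, so it has to stay masked to the end. A benzyl ether comes off under neutral conditions that leave ketones and bridge alone. The forward step only has to avoid reducing the diaryl ketones.

14 back to 13. The two methyl–oxygen bonds on the rings A are cut. In 13 the ketone marks the three oxygens of each ring A: two are ortho and hydrogen-bonded or shielded, one is para, free and the most acidic. The oxygens of the symmetric bis-triol therefore need not be differentiated before the ketones exist. The demand is one alkylation per ring at the para oxygen, which stands next to the bridge.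

13 back to 7 and 11. The two bonds between the rings A and the ketone carbons are cut. All four unsubstituted ring carbons of 7 are equivalent and the first acyl group deactivates its ring, so symmetry settles the regiochemistry and 13 falls into one bis-triol and two molecules of one acid. The forward step must form a carbon–carbon bond from a di-ortho-substituted acyl donor (activated as 12) in the presence of six free hydroxyls and an acid-sensitive bridge.

11 back to 8 through 10 and 9. The ester C–O bond, the methyl–oxygen bond and the benzyl–oxygen bond of ring B are cut in this order. In 8 the hydroxyl next to the ester is hydrogen-bonded and slow, so benzylation of the other one followed by methylation needs no protecting-group detour. The only demand is a forcing hydrolysis of the hindered ester 10.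

7 back to 5 (key disconnection). In each ring the bond between the bridge-bearing carbon and one neighbouring C–OH carbon is cut; these are C6–C1 and C8–C13 of 5. Both rings unfold into one unbranched chain in which the bridge is C7 and is never introduced as an electrophile, so over-bridging cannot occur. The gain is from a bis-arene to an acyclic, symmetric tetraketo diester. The forward step asks C6 and C8, each activated by one carbonyl only, to acylate onto the esters although C2, C4, C10 and C12 are more acidic, and although lactonization through oxygen and an aldol closure between the two arms (C4 onto C9, C10 onto C5) are open. The design answer has two parts: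
- 5 is kept as the plain dimethyl ester. A more reactive acyl group or an enol-ether mask at C3 would favour lactonization.
- 5 is run as the tetraenolate 6, never as the fully deprotonated hexa-anion, in which the esters would be enolates and no longer electrophilic.

5 back to 2 and two molecules of 3. The C4–C5 and C9–C10 bonds are cut. A five-carbon bis-acyl donor is set against two four-carbon nucleophiles that react at their terminal carbon as the dianion 4, the natural polarity of both partners. The amide leaving group of 2 is chosen so that the tetrahedral adducts hold until the quench. The forward step then needs only excess 4 and a cold acidic work-up.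

2 back to 1. The two amide C–N bonds are cut, which leads to the commercial diester.

## Other disconnections considered

Alternative 1: The cut is, in each ring A, the bond between the acyl-bearing carbon and the neighbouring C–OH carbon next to the bridge carbon. The precursor is the methylene-bridged bis(4-methoxy-2-pyranone) A2, which carries a ring B 1,3-diketone side chain on each C6. A2 would come from the bridged bis(4-methoxy-6-methyl-2-pyranone) A3 by twofold deprotonation at the 6-methyl groups and acylation with a ring B ester such as 10. In the forward key step Mg(OMe)2 in methanol would open both lactones; the 1,3-diketone carbon of each chain would then close onto the freed ester to give A1, which has the structure of 14.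
- In its favour: the nucleophilic carbon is the most acidic one of the chain, and the lactone-to-acylphloroglucinol recyclization is a known reaction type. The ring A methyl ether is carried in by the pyranone, and the ketone enters by ester acylation, not by Friedel–Crafts chemistry.
- Against it: the twofold acylation of A3 with a di-ortho-substituted benzoate is demanding, since each product is an acidic diketone that consumes base. The bridge of A3 and A2 joins two vinylogous ester carbons and may be lost by retro-Michael cleavage under methoxide.
- Comparison: on mechanism Alternative 1 is the better plan, because acidity and nucleophile match. On structure it is also better, because no selective methylation is needed. In step count it is equal or slightly shorter. The chosen plan has the simpler building blocks and avoids the hindered ester acylation, but it pays with an unprecedented ring closure and two delicate late steps.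

Alternative 2: The cut is the aryl–carbonyl bond on the ring B side together with the bond from ring B to its future methyl carbon. The bis(β-keto ester) A5, a fully O-differentiated bis-ring-A unit, would be treated with the silyl triflate A6 and CsF. The aryne released from A6 would insert into the ketone–CH2 bond of each arm to give A4.
- In its favour: the most hindered bond of the target would form under mild fluoride conditions by a known acyl-alkylation of arynes. The regiochemistry follows the usual preference of a 3-methoxyaryne. All ring A oxygens are fixed beforehand (methyl in place, the others benzylated).
- Against it: A4 carries CH2CO2Me where a methyl group is needed, so hydrolysis and a difficult decarboxylation of an arylacetic acid must follow, besides the removal of six benzyl groups. A5 itself requires the bridged, differentiated bis-phloroglucinol and a twofold C-acylation, so the problems of the chosen route are moved, not solved. Two insertions at hindered aryl ketones compete with simple α-arylation.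
- Comparison: the key reaction of Alternative 2 is better precedented than the chosen Claisen closure, and its control of the O-substitution pattern is equal or better. On step economy and on the overall structural problem it is clearly worse.

Alternative 3: The cut is the pair of ring A–ketone bonds. The symmetric bis-triol A8 (the structure of 7) would be made in one step from benzene-1,3,5-triol A9 and formaldehyde. It would be acylated with the mixed anhydride 12 to give A7 (the structure of 13), followed by para-selective methylation and hydrogenolysis.
- In its favour: every reaction is of a known type, and the bis-triol takes one step instead of three.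
- Against it: each ring of A9 has three equivalent nucleophilic positions and A8 keeps four, so over-bridging to oligomers competes, and the outcome depends on a large excess of A9 and on separation. The acylation and methylation risks are identical to those of steps 7 and 8 of the chosen route.
- Comparison: from the bis-triol onward the two plans are equal compound for compound. In step economy and reliance on known chemistry Alternative 3 is the better plan. The chosen plan is superior only in how the bridge arises: as a chain carbon that cannot over-react. The price is one reaction without direct precedent.

Key step: step 3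

Assumption: the target has no stereocentre and its SMILES carries no stereodescriptor, so no stereocontrol is planned; equivalents refer to the limiting numbered compound of each step.

## Route

Step 1
Reactants: 1 dimethyl glutarate (dimethyl pentanedioate)
Product: 2 N1,N5-dimethoxy-N1,N5-dimethylpentanediamide
Conditions: MeNH(OMe)·HCl (3 equiv), i-PrMgCl (6 equiv), THF, −20 → 0 °C; aq NH4Cl
Reagents that add atoms: N,O-dimethylhydroxylamine hydrochloride, CNOC.Cl
Why: Aminolysis of both esters by the magnesium amide formed in the flask (ester to Weinreb amide); a glutarate cannot close a Dieckmann ring of reasonable size, so clean twofold conversion is expected.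

Step 2
Reactants: 3 methyl acetoacetate (methyl 3-oxobutanoate); 2 N1,N5-dimethoxy-N1,N5-dimethylpentanediamide
Product: 5 dimethyl 3,5,9,11-tetraoxotridecanedioate, via sodium lithium dianion 4 (not isolated)
Conditions: 3 (5 equiv), NaH (5 equiv), THF, 0 °C; n-BuLi (5 equiv), 0 °C; then 2, 0 °C → rt; cold 1 M HCl
Reagents that add atoms: none
Why: Acylation of the acetoacetate dianion at its terminal carbon (Huckin–Weiler type) by a Weinreb amide; the chelated tetrahedral adducts persist until the acid quench, so the new ketones and the 1,5-diketone relationship never meet base and overaddition is excluded.

Step 3
Reactants: 5 dimethyl 3,5,9,11-tetraoxotridecanedioate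
Product: 7 2,2'-methylenebis(benzene-1,3,5-triol), via tetrapotassium tetraenolate 6 (not isolated)
Conditions: KN(SiMe3)2 (4.8 equiv), 18-crown-6 (4.8 equiv), THF (0.02 M), Ar, −78 → 60 °C; then degassed 2 M HCl, 0 °C
Reagents that add atoms: none
Why: Proposed new method: KN(SiMe3)2 first removes the protons at C4/C10 and C2/C12, so that in the resting state 6 every ketone and both esters are masked as enolates and neither lactonization to a 4-hydroxy-2-pyranone nor the aldol closure between the arms can start. Through HN(SiMe3)2 as proton shuttle, 6 should equilibrate with a small amount of the tautomer that is protonated at C2 and deprotonated at C6, a Hauser-type 1,3-diketone dianion whose terminal carbanion C6 is its most nucleophilic site and lies six atoms from the now free ester carbonyl C1. Attack of C6 on C1 (6-exo-trig at the ester carbon, an intramolecular Claisen condensation), loss of methoxide and enolization give the first benzene-1,3,5-triol ring as its phenoxide, the thermodynamic sink, and the same sequence at C8/C13 closes the second ring, again 6-exo-trig. The closest known reaction types are the Claisen cyclization of 3,5,7-triketo esters to acylphloroglucinols and the base-induced cyclization of 5-oxoalkanoates to cyclohexane-1,3-diones, where a ketone α-carbon with a single activating group closes onto an ester; new here is that this carbon must compete with two more acidic positions of the same chain. No stereocentre is formed. The selectivity needed is C-acylation at C6 over O-acylation by the C5 enolate oxygen; it rests on the higher nucleophilicity of the terminal carbanion, on the potassium counter-ion with 18-crown-6, which loosens the chelate that would hold C2 and C6 apart, on the slight excess of base that keeps C2 deprotonated in the bulk, and on the aromatic phenoxide as sink should some lactone form and be reopened by the liberated methoxide. Because the bridge is C7 of the chain, no one-carbon electrophile is used and oligomeric bridging cannot occur.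

Step 4
Reactants: 8 ethyl 2,4-dihydroxy-6-methylbenzoate (ethyl orsellinate)
Product: 9 ethyl 4-(benzyloxy)-2-hydroxy-6-methylbenzoate
Conditions: BnBr (1.05 equiv), K2CO3 (1.1 equiv), acetone, reflux
Reagents that add atoms: benzyl bromide, BrCc1ccccc1
Why: Williamson etherification; the 2-OH is hydrogen-bonded to the ester carbonyl and hindered, so the 4-OH should be alkylated selectively.

Step 5
Reactants: 9 ethyl 4-(benzyloxy)-2-hydroxy-6-methylbenzoate
Product: 10 ethyl 4-(benzyloxy)-2-methoxy-6-methylbenzoate
Conditions: MeI (3 equiv), K2CO3 (3 equiv), DMF, 60 °C
Reagents that add atoms: iodomethane, CI
Why: Williamson etherification of the remaining chelated phenol under more forcing conditions; no other acidic site is present.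

Step 6
Reactants: 10 ethyl 4-(benzyloxy)-2-methoxy-6-methylbenzoate
Product: 11 4-(benzyloxy)-2-methoxy-6-methylbenzoic acid
Conditions: KOH (10 equiv), DMSO/H2O 4:1, 110 °C; then 1 M HCl, 0 °C
Reagents that add atoms: potassium hydroxide, [K+].[OH-]
Why: Saponification; the di-ortho-substituted ester needs hot hydroxide in a dipolar solvent, which benzyl and methyl aryl ethers tolerate, and cold acidification avoids decarboxylation of the electron-rich acid.

Step 7
Reactants: 11 4-(benzyloxy)-2-methoxy-6-methylbenzoic acid; 7 2,2'-methylenebis(benzene-1,3,5-triol)
Product: 13 [methylenebis(2,4,6-trihydroxybenzene-3,1-diyl)]bis{[4-(benzyloxy)-2-methoxy-6-methylphenyl]methanone}, via mixed trifluoroacetic anhydride 12 (not isolated)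
Conditions: 11 (2.3 equiv), (CF3CO)2O (2.2 equiv), CH2Cl2, 0 °C; then 7, MeCN, 0 °C → rt; then MeOH, aq NaHCO3
Reagents that add atoms: none
Why: Friedel–Crafts acylation through a mixed anhydride: the di-ortho-substituted, para-alkoxy acid should ionize from 12 to its acylium ion, which the phloroglucinol nuclei capture at carbon; all four free ring positions of 7 are equivalent and the first acyl group deactivates its ring, so one ketone per ring is expected, and aryl trifluoroacetates are cleaved in the bicarbonate work-up.

Step 8
Reactants: 13 [methylenebis(2,4,6-trihydroxybenzene-3,1-diyl)]bis{[4-(benzyloxy)-2-methoxy-6-methylphenyl]methanone}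
Product: 14 [methylenebis(2,6-dihydroxy-4-methoxybenzene-3,1-diyl)]bis{[4-(benzyloxy)-2-methoxy-6-methylphenyl]methanone}
Conditions: MeI (2.1 equiv), K2CO3 (2.2 equiv), acetone, rt
Reagents that add atoms: iodomethane, CI
Why: Selective Williamson methylation: in each ring A the hydroxyl para to the ketone is the most acidic and the only one neither hydrogen-bonded to nor shielded by the aroyl group, as in the known para-selective monoalkylation of 2,4,6-trihydroxyaryl ketones, so limiting base and iodomethane should methylate it first.

Step 9
Reactants: 14 [methylenebis(2,6-dihydroxy-4-methoxybenzene-3,1-diyl)]bis{[4-(benzyloxy)-2-methoxy-6-methylphenyl]methanone}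
Product: 15 digriseophene A, [methylenebis(2,6-dihydroxy-4-methoxybenzene-3,1-diyl)]bis[(4-hydroxy-2-methoxy-6-methylphenyl)methanone]
Conditions: H2 (1 atm), 10% Pd/C, EtOAc/MeOH, rt
Reagents that add atoms: none
Why: Hydrogenolysis of the two benzyl aryl ethers; the hindered, hydrogen-bonded diaryl ketones and the diarylmethane bridge should stay intact if the reaction is stopped after uptake of two equivalents of hydrogen.

## Compound list

1 | dimethyl glutarate | COC(=O)CCCC(=O)OC | starting material
2 | N1,N5-dimethoxy-N1,N5-dimethylpentanediamide | CON(C)C(=O)CCCC(=O)N(C)OC | intermediate
3 | methyl acetoacetate | COC(=O)CC(C)=O | starting material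
4 | sodium lithium dianion of methyl acetoacetate (C2 and C4 deprotonated; not isolated) | [CH2-]C(=O)[CH-]C(=O)OC.[Na+].[Li+] | intermediate
5 | dimethyl 3,5,9,11-tetraoxotridecanedioate | COC(=O)CC(=O)CC(=O)CCCC(=O)CC(=O)CC(=O)OC | intermediate
6 | tetrapotassium tetraenolate of 5 (deprotonated at C2, C4, C10 and C12; not isolated) | COC(=O)[CH-]C(=O)[CH-]C(=O)CCCC(=O)[CH-]C(=O)[CH-]C(=O)OC.[K+].[K+].[K+].[K+] | intermediate
7 | 2,2'-methylenebis(benzene-1,3,5-triol) | Oc1cc(O)c(Cc2c(O)cc(O)cc2O)c(O)c1 | intermediate
8 | ethyl 2,4-dihydroxy-6-methylbenzoate (ethyl orsellinate) | CCOC(=O)c1c(C)cc(O)cc1O | starting material
9 | ethyl 4-(benzyloxy)-2-hydroxy-6-methylbenzoate | CCOC(=O)c1c(C)cc(OCc2ccccc2)cc1O | intermediate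
10 | ethyl 4-(benzyloxy)-2-methoxy-6-methylbenzoate | CCOC(=O)c1c(C)cc(OCc2ccccc2)cc1OC | intermediate
11 | 4-(benzyloxy)-2-methoxy-6-methylbenzoic acid | COc1cc(OCc2ccccc2)cc(C)c1C(=O)O | intermediate
12 | 4-(benzyloxy)-2-methoxy-6-methylbenzoic trifluoroacetic anhydride (not isolated) | COc1cc(OCc2ccccc2)cc(C)c1C(=O)OC(=O)C(F)(F)F | intermediate
13 | [methylenebis(2,4,6-trihydroxybenzene-3,1-diyl)]bis{[4-(benzyloxy)-2-methoxy-6-methylphenyl]methanone} | Oc1cc(O)c(C(=O)c2c(C)cc(OCc3ccccc3)cc2OC)c(O)c1Cc1c(O)cc(O)c(C(=O)c2c(C)cc(OCc3ccccc3)cc2OC)c1O | intermediate
14 | [methylenebis(2,6-dihydroxy-4-methoxybenzene-3,1-diyl)]bis{[4-(benzyloxy)-2-methoxy-6-methylphenyl]methanone} | COc1cc(O)c(C(=O)c2c(C)cc(OCc3ccccc3)cc2OC)c(O)c1Cc1c(OC)cc(O)c(C(=O)c2c(C)cc(OCc3ccccc3)cc2OC)c1O | intermediate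
15 | digriseophene A | COc1cc(O)c(C(=O)c2c(C)cc(O)cc2OC)c(O)c1Cc1c(OC)cc(O)c(C(=O)c2c(C)cc(O)cc2OC)c1O | target

## Step count and least certain steps

Total: 9 steps. Longest linear sequence: 6 steps (steps 1, 2, 3, 7, 8, 9; the ring B branch through steps 4, 5, 6, 7, 8, 9 is equally long).

Step 3 (key step, proposed new method).
- What may go wrong: the population of the tautomer deprotonated at C6 or C8 may be too small, so the chain survives unchanged until slower processes take over. These are lactonization through the C5 or C9 enolate oxygen whenever an arm is protonated at C2 or C12, aldol condensation between the arms whenever a diketone unit is not enolized, and intermolecular Claisen condensation. Once formed, the polyphenoxide of 7 may be oxidized or may exchange at the bridge.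
- Fallback (known chemistry): this fallback leaves the route at none of the numbered compounds; the branch 1 to 6 is given up. Purchased benzene-1,3,5-triol in large excess is condensed with aqueous formaldehyde in dilute HCl at room temperature, a known electrophilic bridging that gives 7 besides higher oligomers. 7 is separated by crystallization after recovery of the excess triol, and the route is rejoined at 7. No compound outside the compound list is made.

Step 7.
- What may go wrong: O-acylation of the phenols in place of C-acylation, C-trifluoroacetylation of the very nucleophilic rings, and acid-induced scission or exchange at the methylene bridge before the rings are deactivated.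
- Fallback: it sets out from 11 and reverses the order of acylation and bridging. 11 is activated as before and used to acylate purchased benzene-1,3,5-triol in excess (one nucleus, three equivalent positions, no bridge to lose), which gives [4-(benzyloxy)-2-methoxy-6-methylphenyl](2,4,6-trihydroxyphenyl)methanone F1. F1 is then bridged with 0.5 equivalent of aqueous formaldehyde under mild acid, the known way to methylene-bis(acylphloroglucinols), and the route is rejoined at 13.

Step 8.
- What may go wrong: loss of regioselectivity, because the para hydroxyl stands next to the bridge while one ortho hydroxyl is less hindered, and overalkylation. Errors multiply over the two rings.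
- Fallback: it sets out from 11 and passes through the monomeric ketone F1 described under step 7. F1 is methylated at the unhindered para hydroxyl at the monomer stage (MeI, K2CO3, acetone) to [4-(benzyloxy)-2-methoxy-6-methylphenyl](2,6-dihydroxy-4-methoxyphenyl)methanone F2, which is purified as a single small molecule. F2 is then bridged with 0.5 equivalent of formaldehyde at one of its two equivalent free positions, and the route is rejoined at 14.

Step 2.
- What may go wrong: enolization of the amide in place of addition, incomplete second acylation, and cyclization of 5 (lactonization or aldol closure between the arms) during acidic work-up and purification.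
- Fallback: it sets out from 3 and uses neutral conditions. 3 is silylated (Me3SiCl, Et3N) to methyl 3-[(trimethylsilyl)oxy]but-2-enoate F3. F3 is converted with LiN(i-Pr)2 and Me3SiCl into 1-methoxy-1,3-bis[(trimethylsilyl)oxy]buta-1,3-diene F4. Two equivalents of F4 are acylated at the terminal carbon by purchased glutaryl dichloride (CH2Cl2, −78 → 20 °C, aqueous work-up), a known route to 3,5-dioxo esters, and the route is rejoined at 5.

## Further compounds

F0 | step 3 | none | none
F1 | step 7 | [4-(benzyloxy)-2-methoxy-6-methylphenyl](2,4,6-trihydroxyphenyl)methanone | COc1cc(OCc2ccccc2)cc(C)c1C(=O)c1c(O)cc(O)cc1O
F2 | step 8 | [4-(benzyloxy)-2-methoxy-6-methylphenyl](2,6-dihydroxy-4-methoxyphenyl)methanone | COc1cc(O)c(C(=O)c2c(C)cc(OCc3ccccc3)cc2OC)c(O)c1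
F3 | step 2 | methyl 3-[(trimethylsilyl)oxy]but-2-enoate (mixture of double-bond isomers) | COC(=O)C=C(C)O[Si](C)(C)C
F4 | step 2 | 1-methoxy-1,3-bis[(trimethylsilyl)oxy]buta-1,3-diene (geometry at the ketene acetal not defined) | COC(O[Si](C)(C)C)=CC(=C)O[Si](C)(C)C
A1 | alternative 1 | digriseophene A bis(benzyl ether) at the ring B hydroxyls (structure of 14) | COc1cc(O)c(C(=O)c2c(C)cc(OCc3ccccc3)cc2OC)c(O)c1Cc1c(OC)cc(O)c(C(=O)c2c(C)cc(OCc3ccccc3)cc2OC)c1O
A2 | alternative 1 | 3,3'-methylenebis{6-[2-(4-benzyloxy-2-methoxy-6-methylphenyl)-2-oxoethyl]-4-methoxy-2H-pyran-2-one} | COc1cc(CC(=O)c2c(C)cc(OCc3ccccc3)cc2OC)oc(=O)c1Cc1c(OC)cc(CC(=O)c2c(C)cc(OCc3ccccc3)cc2OC)oc1=O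
A3 | alternative 1 | 3,3'-methylenebis(4-methoxy-6-methyl-2H-pyran-2-one) | COc1cc(C)oc(=O)c1Cc1c(OC)cc(C)oc1=O
A4 | alternative 2 | hexabenzyl bis-benzophenone with CH2CO2Me in place of each ring B methyl | COc1cc(OCc2ccccc2)c(C(=O)c2c(CC(=O)OC)cc(OCc3ccccc3)cc2OC)c(OCc2ccccc2)c1Cc1c(OC)cc(OCc2ccccc2)c(C(=O)c2c(CC(=O)OC)cc(OCc3ccccc3)cc2OC)c1OCc1ccccc1
A5 | alternative 2 | dimethyl 3,3'-[methylenebis(2,4-bis(benzyloxy)-6-methoxybenzene-3,1-diyl)]bis(3-oxopropanoate) | COc1cc(OCc2ccccc2)c(C(=O)CC(=O)OC)c(OCc2ccccc2)c1Cc1c(OC)cc(OCc2ccccc2)c(C(=O)CC(=O)OC)c1OCc1ccccc1
A6 | alternative 2 | 5-(benzyloxy)-3-methoxy-2-(trimethylsilyl)phenyl trifluoromethanesulfonate | COc1cc(OCc2ccccc2)cc(OS(=O)(=O)C(F)(F)F)c1[Si](C)(C)C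
A7 | alternative 3 | bis-benzophenone with three free hydroxyls on each ring A and benzyl ethers on ring B (structure of 13) | Oc1cc(O)c(C(=O)c2c(C)cc(OCc3ccccc3)cc2OC)c(O)c1Cc1c(O)cc(O)c(C(=O)c2c(C)cc(OCc3ccccc3)cc2OC)c1O
A8 | alternative 3 | 2,2'-methylenebis(benzene-1,3,5-triol) (structure of 7) | Oc1cc(O)c(Cc2c(O)cc(O)cc2O)c(O)c1
A9 | alternative 3 | benzene-1,3,5-triol | Oc1cc(O)cc(O)c1
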